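Ring B is made, not bought. Its edge (ring-C oxygen on C4', oxygen on C5', C8 on C3', carbon on C1') is the footprint of a furan–ynol ether benzannulation. One gold-catalysed operation on an ethynyl ether forms C3'–C4' and C5'–C6', closes dihydrofuran ring C and aromatic ring B, and moves the furan oxygen to C5' as the phenol that becomes the 5'-methoxy group. The precursor is the ethynyl ether of a syn-aldol-derived (1R,2S)-1-(3,4,5-trimethoxyphenyl)-2-[4-(silyloxymethyl)furan-2-yl]propane-1,3-diol 3-silyl ether, so C7 and C8 are set by an Evans aldol before the arene exists.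

Key step: step 8

Remark: neolignan numbering is used (ring A with C7–C9; ring B C1'–C6' with C7'–C9'; ring C the dihydrofuran), and 1 and 2 are taken as catalogue items.

Step 1
Reactants: 1 methyl 5-bromofuran-3-carboxylate; 2 (2-tert-butoxy-2-oxoethyl)zinc bromide
Product: 3 tert-butyl 2-[4-(methoxycarbonyl)furan-2-yl]acetate
Conditions: Pd(dba)2 (2 mol %), XPhos (4 mol %), THF, rt → 60 °C
Reagents that add atoms: none
Why: Negishi-type cross-coupling of a Reformatsky zinc enolate with a heteroaryl bromide: the electron-poor 2-bromofuran should add readily to zerovalent palladium, and the zinc enolate is too mild to attack either ester.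

Step 2
Reactants: 3 tert-butyl 2-[4-(methoxycarbonyl)furan-2-yl]acetate
Product: 4 2-[4-(methoxycarbonyl)furan-2-yl]acetic acid
Conditions: TFA/CH2Cl2 (1:4), 0 °C → rt
Reagents that add atoms: none
Why: Acidolysis of a tert-butyl ester by E1 loss of isobutene, which leaves the methyl ester intact and is tolerated by the ester-deactivated furan.

Step 3
Reactants: 4 2-[4-(methoxycarbonyl)furan-2-yl]acetic acid; 5 (R)-4-benzyl-1,3-oxazolidin-2-one
Product: 7 (4R)-4-benzyl-3-{2-[4-(methoxycarbonyl)furan-2-yl]acetyl}-1,3-oxazolidin-2-one, via mixed pivalic anhydride 6 (not isolated)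
Conditions: t-BuCOCl, Et3N, THF, −20 °C; then LiCl, 5, −20 °C → rt
Reagents that add atoms: none
Why: N-Acylation of the oxazolidinone through a mixed anhydride under LiCl/Et3N activation; the hindered pivaloyl carbonyl directs attack to the arylacetyl carbonyl.

Step 4
Reactants: 7 (4R)-4-benzyl-3-{2-[4-(methoxycarbonyl)furan-2-yl]acetyl}-1,3-oxazolidin-2-one; 8 3,4,5-trimethoxybenzaldehyde
Product: 10 (4R)-4-benzyl-3-[(2S,3R)-3-hydroxy-2-[4-(methoxycarbonyl)furan-2-yl]-3-(3,4,5-trimethoxyphenyl)propanoyl]-1,3-oxazolidin-2-one, via Z-boron enolate 9 (not isolated)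
Conditions: n-Bu2BOTf, i-Pr2NEt, CH2Cl2, −78 → 0 °C; 8, −78 → 0 °C; NaH2PO4/Na2HPO4 buffer (pH 7), MeOH, H2O2, 0 °C
Reagents that add atoms: none
Why: Evans syn aldol reaction: Z-boron enolate 9 should add to the aldehyde through a chair Zimmerman–Traxler transition state on the enolate face remote from the benzyl group, which sets C8 as 2S and C7 as 3R in one event.

Step 5
Reactants: 10 (4R)-4-benzyl-3-[(2S,3R)-3-hydroxy-2-[4-(methoxycarbonyl)furan-2-yl]-3-(3,4,5-trimethoxyphenyl)propanoyl]-1,3-oxazolidin-2-one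
Product: 12 (1R,2S)-2-[4-(hydroxymethyl)furan-2-yl]-1-(3,4,5-trimethoxyphenyl)propane-1,3-diol, via ester diol 11 (not isolated)
Conditions: LiBH4, MeOH, THF, 0 °C → 45 °C
Reagents that add atoms: none
Why: Borohydride reduction: the activated exocyclic imide carbonyl is reduced at 0 °C with release of the auxiliary and the furoate ester on warming, so all three hydroxyls appear in one operation under conditions that should leave C7 and C8 intact.

Step 6
Reactants: 12 (1R,2S)-2-[4-(hydroxymethyl)furan-2-yl]-1-(3,4,5-trimethoxyphenyl)propane-1,3-diol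
Product: 13 (1R,2S)-1-(3,4,5-trimethoxyphenyl)-3-[(triisopropylsilyl)oxy]-2-(4-{[(triisopropylsilyl)oxy]methyl}furan-2-yl)propan-1-ol
Conditions: i-Pr3SiCl (2.2 equiv), imidazole, DMF, 0 °C → rt
Reagents that add atoms: chlorotri(propan-2-yl)silane, CC(C)[Si](Cl)(C(C)C)C(C)C
Why: Sterically controlled silylation: the bulky chlorosilane should take the two primary hydroxyls and leave the flanked benzylic C7 hydroxyl free, and triisopropylsilyl is preferred to smaller silyl groups because it resists O-to-O migration to the C7 alkoxide in step 7.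

Step 7
Reactants: 13 (1R,2S)-1-(3,4,5-trimethoxyphenyl)-3-[(triisopropylsilyl)oxy]-2-(4-{[(triisopropylsilyl)oxy]methyl}furan-2-yl)propan-1-ol; 14 trichloroethylene
Product: 17 ethynyl (1R,2S)-1-(3,4,5-trimethoxyphenyl)-3-[(triisopropylsilyl)oxy]-2-(4-{[(triisopropylsilyl)oxy]methyl}furan-2-yl)propyl ether, via dichlorovinyl ether 15 (not isolated), via lithium alkynyl ether 16 (not isolated)
Conditions: KH (1.5 equiv), THF, 0 °C; 14 (1.1 equiv), −50 °C → rt; n-BuLi (2.5 equiv), −78 → −40 °C; MeOH, −78 °C; cold work-up, used at once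
Reagents that add atoms: none
Why: Ynol ether synthesis from trichloroethylene: the potassium alkoxide adds to dichloroacetylene generated in situ to give 15, n-BuLi eliminates HCl and exchanges the remaining chlorine to give 16, and protonation gives 17, every bond change lying beyond the C7 oxygen so that C7 and C8 are untouched.

Step 8
Reactants: 17 ethynyl (1R,2S)-1-(3,4,5-trimethoxyphenyl)-3-[(triisopropylsilyl)oxy]-2-(4-{[(triisopropylsilyl)oxy]methyl}furan-2-yl)propyl ether
Product: 19 (2R,3S)-2-(3,4,5-trimethoxyphenyl)-3,5-bis{[(triisopropylsilyl)oxy]methyl}-2,3-dihydro-1-benzofuran-7-ol, via arene oxide 18 (not isolated)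
Conditions: (Ph3P)AuNTf2 (3 mol %), 4 Å MS, CH2Cl2, −20 → 0 °C
Reagents that add atoms: none
Why: This is a gold-catalysed furan–yne phenol synthesis, a reaction type known for furans tethered to alkynyl ethers and ynamides and applied here to a new tether that carries two stereocentres and a 4-substituted furan. Monovalent gold binds the ynol ether and makes its oxygen-bearing carbon electrophilic; furan C2 attacks it in a 5-exo-dig closure that forms C3'–C4' and ring C, and the cyclopropyl gold carbenoid so formed unravels the furan to a dienal carbene. The aldehyde oxygen then adds to the carbene carbon and, after loss of gold, 6π ring closure forms C5'–C6' (ring B) as arene oxide 18, which opens toward the cation stabilised by the ring oxygen on C4' and tautomerises to the C5' phenol. No stereocentre is created: C7 and C8 lie in the tether, no bond to either is broken, and the configuration set in step 4 becomes the trans relationship across ring C. The step needs regioselectivity (furan C2 to the internal alkyne carbon, hydroxyl on C5') and chemoselectivity against ionisation, sigmatropic shift or hydration of the benzylic ynol ether. The three-atom C8–C7–O tether allows only the 5-exo mode, the polarity of the ynol ether and the C4' oxygen fix the site of the hydroxyl, and low temperature, a dry non-nucleophilic medium and fast intramolecular capture by the electron-rich furan should hold the side paths back.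

Step 9
Reactants: 19 (2R,3S)-2-(3,4,5-trimethoxyphenyl)-3,5-bis{[(triisopropylsilyl)oxy]methyl}-2,3-dihydro-1-benzofuran-7-ol
Product: 20 (2R,3S)-7-methoxy-2-(3,4,5-trimethoxyphenyl)-3,5-bis{[(triisopropylsilyl)oxy]methyl}-2,3-dihydro-1-benzofuran
Conditions: MeI, K2CO3, acetone, rt
Reagents that add atoms: iodomethane, CI
Why: Williamson ether synthesis on the only acidic hydroxyl, run directly on the freshly filtered phenol so that the air-sensitive catechol monoether is capped before it can oxidise.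

Step 10
Reactants: 20 (2R,3S)-7-methoxy-2-(3,4,5-trimethoxyphenyl)-3,5-bis{[(triisopropylsilyl)oxy]methyl}-2,3-dihydro-1-benzofuran
Product: 21 [(2R,3S)-7-methoxy-2-(3,4,5-trimethoxyphenyl)-2,3-dihydro-1-benzofuran-3,5-diyl]dimethanol
Conditions: Bu4NF, THF, 0 °C → rt
Reagents that add atoms: none
Why: Fluoride-induced desilylation removes both primary silyl ethers at once; neither the aryl methyl ethers nor ring C react with fluoride.

Step 11
Reactants: 21 [(2R,3S)-7-methoxy-2-(3,4,5-trimethoxyphenyl)-2,3-dihydro-1-benzofuran-3,5-diyl]dimethanol; 22 methyl (triphenylphosphoranylidene)acetate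
Product: 24 methyl (2E)-3-[(2R,3S)-3-(hydroxymethyl)-7-methoxy-2-(3,4,5-trimethoxyphenyl)-2,3-dihydro-1-benzofuran-5-yl]prop-2-enoate, via aldehyde 23 (not isolated)
Conditions: activated MnO2 (15 equiv), 22 (1.3 equiv), CH2Cl2, rt → 40 °C
Reagents that add atoms: none
Why: Tandem MnO2 oxidation–Wittig olefination: MnO2 oxidises only the benzylic C7' alcohol to aldehyde 23, which the stabilised ylide traps in situ as the E-enoate, while the saturated C9 alcohol is inert.

Step 12
Reactants: 24 methyl (2E)-3-[(2R,3S)-3-(hydroxymethyl)-7-methoxy-2-(3,4,5-trimethoxyphenyl)-2,3-dihydro-1-benzofuran-5-yl]prop-2-enoate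
Product: 25 (-)-(7R,8S,7'E)-3,4,5,5'-tetramethoxy-4',7-epoxy-8,3'-neolign-7'-ene-9,9'-diol
Conditions: i-Bu2AlH (4 equiv), CH2Cl2, −78 °C; aq. potassium sodium tartrate
Reagents that add atoms: none
Why: Hydride 1,2-reduction of an α,β-unsaturated ester with i-Bu2AlH at low temperature should give the allylic alcohol with the E geometry retained; the first equivalent is consumed by the C9 hydroxyl.

Compound list
1 | methyl 5-bromofuran-3-carboxylate | COC(=O)c1coc(Br)c1 | starting material
2 | (2-tert-butoxy-2-oxoethyl)zinc bromide | Br[Zn]CC(=O)OC(C)(C)C | starting material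
3 | tert-butyl 2-[4-(methoxycarbonyl)furan-2-yl]acetate | COC(=O)c1coc(CC(=O)OC(C)(C)C)c1 | intermediate
4 | 2-[4-(methoxycarbonyl)furan-2-yl]acetic acid | COC(=O)c1coc(CC(=O)O)c1 | intermediate
5 | (R)-4-benzyl-1,3-oxazolidin-2-one | O=C1N[C@H](Cc2ccccc2)CO1 | starting material
6 | 2-[4-(methoxycarbonyl)furan-2-yl]acetic pivalic anhydride | COC(=O)c1coc(CC(=O)OC(=O)C(C)(C)C)c1 | intermediate (not isolated)
7 | (4R)-4-benzyl-3-{2-[4-(methoxycarbonyl)furan-2-yl]acetyl}-1,3-oxazolidin-2-one | COC(=O)c1coc(CC(=O)N2C(=O)OC[C@H]2Cc2ccccc2)c1 | intermediate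
8 | 3,4,5-trimethoxybenzaldehyde | COc1cc(C=O)cc(OC)c1OC | starting material
9 | dibutylboron (Z)-enolate of 7 | CCCCB(CCCC)O/C(=C\c1cc(C(=O)OC)co1)N1C(=O)OC[C@H]1Cc1ccccc1 | intermediate (not isolated)
10 | (4R)-4-benzyl-3-[(2S,3R)-3-hydroxy-2-[4-(methoxycarbonyl)furan-2-yl]-3-(3,4,5-trimethoxyphenyl)propanoyl]-1,3-oxazolidin-2-one | COc1cc([C@H](O)[C@H](C(=O)N2C(=O)OC[C@H]2Cc2ccccc2)c2cc(C(=O)OC)co2)cc(OC)c1OC | intermediate
11 | methyl 5-[(1R,2S)-1,3-dihydroxy-1-(3,4,5-trimethoxyphenyl)propan-2-yl]furan-3-carboxylate | COc1cc([C@H](O)[C@H](CO)c2cc(C(=O)OC)co2)cc(OC)c1OC | intermediate (not isolated)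
12 | (1R,2S)-2-[4-(hydroxymethyl)furan-2-yl]-1-(3,4,5-trimethoxyphenyl)propane-1,3-diol | COc1cc([C@H](O)[C@H](CO)c2cc(CO)co2)cc(OC)c1OC | intermediate
13 | (1R,2S)-1-(3,4,5-trimethoxyphenyl)-3-[(triisopropylsilyl)oxy]-2-(4-{[(triisopropylsilyl)oxy]methyl}furan-2-yl)propan-1-ol | COc1cc([C@H](O)[C@H](CO[Si](C(C)C)(C(C)C)C(C)C)c2cc(CO[Si](C(C)C)(C(C)C)C(C)C)co2)cc(OC)c1OC | intermediate
14 | trichloroethylene | ClC=C(Cl)Cl | starting material
15 | (E)-1,2-dichlorovinyl ether of 13 | COc1cc([C@H](O/C(Cl)=C\Cl)[C@H](CO[Si](C(C)C)(C(C)C)C(C)C)c2cc(CO[Si](C(C)C)(C(C)C)C(C)C)co2)cc(OC)c1OC | intermediate (not isolated)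
16 | lithium alkynyl ether (2-lithioethynyl ether of 13) | COc1cc([C@H](OC#C[Li])[C@H](CO[Si](C(C)C)(C(C)C)C(C)C)c2cc(CO[Si](C(C)C)(C(C)C)C(C)C)co2)cc(OC)c1OC | intermediate (not isolated)
17 | ethynyl (1R,2S)-1-(3,4,5-trimethoxyphenyl)-3-[(triisopropylsilyl)oxy]-2-(4-{[(triisopropylsilyl)oxy]methyl}furan-2-yl)propyl ether | COc1cc([C@H](OC#C)[C@H](CO[Si](C(C)C)(C(C)C)C(C)C)c2cc(CO[Si](C(C)C)(C(C)C)C(C)C)co2)cc(OC)c1OC | intermediate (key-step precursor)
18 | arene oxide: (2R,3S)-6,7-epoxy-2-(3,4,5-trimethoxyphenyl)-3,5-bis{[(triisopropylsilyl)oxy]methyl}-2,3,6,7-tetrahydro-1-benzofuran (epoxide face not fixed; both faces lead to 19) | COc1cc([C@@H]2OC3=C([C@H]2CO[Si](C(C)C)(C(C)C)C(C)C)C=C(CO[Si](C(C)C)(C(C)C)C(C)C)C4OC34)cc(OC)c1OC | intermediate (not isolated)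
19 | (2R,3S)-2-(3,4,5-trimethoxyphenyl)-3,5-bis{[(triisopropylsilyl)oxy]methyl}-2,3-dihydro-1-benzofuran-7-ol | COc1cc([C@@H]2Oc3c(O)cc(CO[Si](C(C)C)(C(C)C)C(C)C)cc3[C@H]2CO[Si](C(C)C)(C(C)C)C(C)C)cc(OC)c1OC | intermediate (key-step product)
20 | (2R,3S)-7-methoxy-2-(3,4,5-trimethoxyphenyl)-3,5-bis{[(triisopropylsilyl)oxy]methyl}-2,3-dihydro-1-benzofuran | COc1cc([C@@H]2Oc3c(OC)cc(CO[Si](C(C)C)(C(C)C)C(C)C)cc3[C@H]2CO[Si](C(C)C)(C(C)C)C(C)C)cc(OC)c1OC | intermediate
21 | [(2R,3S)-7-methoxy-2-(3,4,5-trimethoxyphenyl)-2,3-dihydro-1-benzofuran-3,5-diyl]dimethanol | COc1cc([C@@H]2Oc3c(OC)cc(CO)cc3[C@H]2CO)cc(OC)c1OC | intermediate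
22 | methyl (triphenylphosphoranylidene)acetate | COC(=O)C=P(c1ccccc1)(c1ccccc1)c1ccccc1 | starting material
23 | (2R,3S)-3-(hydroxymethyl)-7-methoxy-2-(3,4,5-trimethoxyphenyl)-2,3-dihydro-1-benzofuran-5-carbaldehyde | COc1cc([C@@H]2Oc3c(OC)cc(C=O)cc3[C@H]2CO)cc(OC)c1OC | intermediate (not isolated)
24 | methyl (2E)-3-[(2R,3S)-3-(hydroxymethyl)-7-methoxy-2-(3,4,5-trimethoxyphenyl)-2,3-dihydro-1-benzofuran-5-yl]prop-2-enoate | COc1cc([C@@H]2Oc3c(OC)cc(/C=C/C(=O)OC)cc3[C@H]2CO)cc(OC)c1OC | intermediate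
25 | (-)-(7R,8S,7'E)-3,4,5,5'-tetramethoxy-4',7-epoxy-8,3'-neolign-7'-ene-9,9'-diol | COc1cc([C@@H]2Oc3c(OC)cc(/C=C/CO)cc3[C@H]2CO)cc(OC)c1OC | target

Total step count: 12. Longest linear sequence: 12 steps (1 → 25); all other inputs are purchased.

Steps most likely to fail

Step 8. The benzylic ynol ether may ionise at C7–O, shift sigmatropically onto ring A or be hydrated before the furan attacks, or the furan may engage the activated alkyne in another mode. The fallback sets out from 2, 5, 8 and 22 and returns at 24; ring B is bought as 5-bromovanillin and ring C is closed last by benzylic substitution. Benzylation (BnBr, K2CO3, DMF) should give 4-(benzyloxy)-3-bromo-5-methoxybenzaldehyde F1, and Wittig reaction with 22 methyl (2E)-3-[4-(benzyloxy)-3-bromo-5-methoxyphenyl]prop-2-enoate F2. Coupling with 2 under the conditions of step 1 should give the tert-butyl arylacetate F3 and TFA the arylacetic acid F4. Activation as the mixed pivalic anhydride F5 and acylation of 5 should give the N-arylacetyl oxazolidinone F6. The boron aldol of step 4 with 8 should give the syn adduct F7. NaBH4 in THF/H2O should remove the auxiliary without touching the enoate and give the 1,3-diol F8, and BCl3 with pentamethylbenzene at −78 °C should free the phenol F9. Catalytic TsOH in CH2Cl2 then ionises the C7 alcohol, and the phenol oxygen should capture the benzylic cation anti to the C8 substituent, giving trans 24 with C8 as set by the aldol.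

Step 7. Silicon may migrate from O9 to the C7 alkoxide under KH, and the labile ynol ether may be lost in the strongly basic one-pot sequence. The fallback sets out from 13 and returns at 16, and so at 17; it builds the ynol ether from a formate, so no alkoxide is ever present. Acetic formic anhydride and pyridine at 0 °C should give the C7 formate F10. Dibromomethylenation of the formyl group (PPh3, CBr4, CH2Cl2) should give the 2,2-dibromovinyl ether F11. n-BuLi (2.2 equiv, THF, −78 °C) should convert F11 by Br/Li exchange, 1,2-shift and deprotonation (Corey–Fuchs-type alkyne synthesis) into lithium alkynyl ether 16, which is protonated to 17 as in step 7.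

Step 4. Retro-aldol cleavage and epimerisation at the acidic C8 position, or eroded facial selectivity of the heteroarylacetyl boron enolate, may spoil the stereodiad. The fallback sets out from 4 and 8 and returns at 11; it changes the enolate class and the auxiliary, so that enolisation is done by a Lewis acid with a weak base and cleavage needs only a mild hydride. Acid 4 is coupled (DCC, DMAP, CH2Cl2) with (R)-4-benzyl-1,3-thiazolidine-2-thione to the N-acyl thiazolidinethione F12. TiCl4, i-Pr2NEt and N-methylpyrrolidinone at −78 °C followed by 8 should give the Evans-syn adduct F13 through a titanium-bound chair transition state. NaBH4 in THF/EtOH at 0 °C should cleave the activated thioimide to ester diol 11, and LiBH4 as in step 5 completes the reduction to 12.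

Further compounds
F1 | step 8 | 4-(benzyloxy)-3-bromo-5-methoxybenzaldehyde | COc1cc(C=O)cc(Br)c1OCc1ccccc1
F2 | step 8 | methyl (2E)-3-[4-(benzyloxy)-3-bromo-5-methoxyphenyl]prop-2-enoate | COC(=O)/C=C/c1cc(Br)c(OCc2ccccc2)c(OC)c1
F3 | step 8 | methyl (2E)-3-[4-(benzyloxy)-3-(2-tert-butoxy-2-oxoethyl)-5-methoxyphenyl]prop-2-enoate | COC(=O)/C=C/c1cc(CC(=O)OC(C)(C)C)c(OCc2ccccc2)c(OC)c1
F4 | step 8 | {2-(benzyloxy)-3-methoxy-5-[(1E)-3-methoxy-3-oxoprop-1-en-1-yl]phenyl}acetic acid | COC(=O)/C=C/c1cc(CC(=O)O)c(OCc2ccccc2)c(OC)c1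
F5 | step 8 | mixed pivalic anhydride of F4 | COC(=O)/C=C/c1cc(CC(=O)OC(=O)C(C)(C)C)c(OCc2ccccc2)c(OC)c1
F6 | step 8 | methyl (2E)-3-[4-(benzyloxy)-3-{2-[(4R)-4-benzyl-2-oxo-1,3-oxazolidin-3-yl]-2-oxoethyl}-5-methoxyphenyl]prop-2-enoate | COC(=O)/C=C/c1cc(CC(=O)N2C(=O)OC[C@H]2Cc2ccccc2)c(OCc2ccccc2)c(OC)c1
F7 | step 8 | methyl (2E)-3-[4-(benzyloxy)-3-{(2R,3R)-1-[(4R)-4-benzyl-2-oxo-1,3-oxazolidin-3-yl]-3-hydroxy-1-oxo-3-(3,4,5-trimethoxyphenyl)propan-2-yl}-5-methoxyphenyl]prop-2-enoate | COc1cc([C@H](O)[C@H](C(=O)N2C(=O)OC[C@H]2Cc2ccccc2)c2cc(/C=C/C(=O)OC)cc(OC)c2OCc2ccccc2)cc(OC)c1OC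
F8 | step 8 | methyl (2E)-3-{4-(benzyloxy)-3-[(1R,2S)-1,3-dihydroxy-1-(3,4,5-trimethoxyphenyl)propan-2-yl]-5-methoxyphenyl}prop-2-enoate | COc1cc([C@H](O)[C@H](CO)c2cc(/C=C/C(=O)OC)cc(OC)c2OCc2ccccc2)cc(OC)c1OC
F9 | step 8 | methyl (2E)-3-{3-[(1R,2S)-1,3-dihydroxy-1-(3,4,5-trimethoxyphenyl)propan-2-yl]-4-hydroxy-5-methoxyphenyl}prop-2-enoate | COc1cc([C@H](O)[C@H](CO)c2cc(/C=C/C(=O)OC)cc(OC)c2O)cc(OC)c1OC
F10 | step 7 | (1R,2S)-1-(3,4,5-trimethoxyphenyl)-3-[(triisopropylsilyl)oxy]-2-(4-{[(triisopropylsilyl)oxy]methyl}furan-2-yl)propyl formate | COc1cc([C@H](OC=O)[C@H](CO[Si](C(C)C)(C(C)C)C(C)C)c2cc(CO[Si](C(C)C)(C(C)C)C(C)C)co2)cc(OC)c1OC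
F11 | step 7 | 2,2-dibromovinyl ether of 13 | COc1cc([C@H](OC=C(Br)Br)[C@H](CO[Si](C(C)C)(C(C)C)C(C)C)c2cc(CO[Si](C(C)C)(C(C)C)C(C)C)co2)cc(OC)c1OC
F12 | step 4 | methyl 5-{2-[(4R)-4-benzyl-2-thioxo-1,3-thiazolidin-3-yl]-2-oxoethyl}furan-3-carboxylate | COC(=O)c1coc(CC(=O)N2C(=S)SC[C@H]2Cc2ccccc2)c1
F13 | step 4 | methyl 5-{(2S,3R)-1-[(4R)-4-benzyl-2-thioxo-1,3-thiazolidin-3-yl]-3-hydroxy-1-oxo-3-(3,4,5-trimethoxyphenyl)propan-2-yl}furan-3-carboxylate | COc1cc([C@H](O)[C@H](C(=O)N2C(=S)SC[C@H]2Cc2ccccc2)c2cc(C(=O)OC)co2)cc(OC)c1OC
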